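**Retrosynthetic overview**

1. The target is a trans-2,5-disubstituted oxane (O1, C2–C6) with a prop-2-enoic acid on C2 and, on C5, a chain ending in a (3R)-allylic alcohol next to a 1,1-disubstituted alkene. The acid is released last from its methyl ester. The side-chain C3–C4 bond (carbinol–alkenyl) is cut to an oxane propanal plus the enol triflate of (E)-geranylacetone (asymmetric Ni/Cr coupling), and the propanal comes from hydroformylation of a 5-vinyl oxane.
2. Key disconnection: ring bond C5–C6. C6 is an unsubstituted CH2 bonded only to O1 and C5, a formaldehyde-level carbon that can sit on the C2 oxygen as the CH2 of a methoxymethyl ether and be unmasked as the oxocarbenium ion O1=C6. C5 lies β to O1 and its exocyclic two-carbon stub (a vinyl group) makes it the γ-carbon of an allylsilane, so the only ring is closed once by an intramolecular Hosomi–Sakurai reaction.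
3. The cyclisation substrate is an E/Z mixture of allylsilanes that should converge on one C5 configuration under control of C2. C2 is a carbinol flanked by the acrylate (a Morita–Baylis–Hillman motif) and is set by an amine-catalysed asymmetric MBH reaction of an aldehyde made by cross-metathesis of pent-4-enal with allyltrimethylsilane.
4. Order of events: acyclic chain and C2 (steps 1–4), oxane ring and C5 (step 5), side chain and its carbinol (steps 6–8), free acid (step 9).

Key step: step 5

Remark: (E)-geranylacetone (11) is taken as a commercial single isomer, and the alkene geometry of 3 is deliberately left as the E/Z mixture formed in step 1.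

**Route**

Step 1
Reactants: 1 pent-4-enal; 2 allyltrimethylsilane
Product: 3 6-(trimethylsilyl)hex-4-enal (4E/4Z mixture)
Conditions: second-generation Grubbs catalyst (2 mol%), 2 (3 equiv), CH2Cl2, 40 °C
Reagents that add atoms: none
Why: Olefin cross-metathesis between two unhindered terminal alkenes, driven by loss of ethene and by the excess of the allylsilane partner, should give the internal allylsilane with the aldehyde tolerated by the ruthenium carbene; no stereocentre is formed and the alkene geometry does not need to be controlled.

Step 2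
Reactants: 3 6-(trimethylsilyl)hex-4-enal; 4 1,1,1,3,3,3-hexafluoropropan-2-yl prop-2-enoate
Product: 5 1,1,1,3,3,3-hexafluoropropan-2-yl (3R)-3-hydroxy-2-methylidene-8-(trimethylsilyl)oct-6-enoate (6E/6Z mixture)
Conditions: β-isocupreidine (10 mol%), DMF, −55 °C
Reagents that add atoms: none
Why: Catalytic asymmetric Morita–Baylis–Hillman reaction, in which the quinuclidine nitrogen of β-isocupreidine adds to the activated fluorinated acrylate and the phenolic OH of the catalyst hydrogen-bonds the aldolate so that only one diastereomeric betaine eliminates, which for aliphatic aldehydes should deliver the (R)-carbinol, the future C2 of the oxane (catalyst control).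

Step 3
Reactants: 5 1,1,1,3,3,3-hexafluoropropan-2-yl (3R)-3-hydroxy-2-methylidene-8-(trimethylsilyl)oct-6-enoate
Product: 6 methyl (3R)-3-hydroxy-2-methylidene-8-(trimethylsilyl)oct-6-enoate (6E/6Z mixture)
Conditions: MeOH, Et3N, 0 °C → rt
Reagents that add atoms: methanol, CO
Why: Amine-promoted transesterification of the activated hexafluoroisopropyl ester by methanol should give the more robust methyl ester without touching the allylsilane or the stereocentre.

Step 4
Reactants: 6 methyl (3R)-3-hydroxy-2-methylidene-8-(trimethylsilyl)oct-6-enoate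
Product: 7 methyl (3R)-3-(methoxymethoxy)-2-methylidene-8-(trimethylsilyl)oct-6-enoate (6E/6Z mixture)
Conditions: MeOCH2Cl, iPr2NEt, Bu4NI (catalytic), CH2Cl2, 0 °C → rt
Reagents that add atoms: chloromethyl methyl ether, COCCl
Why: Alkoxymethylation of the secondary alcohol with an α-chloro ether and a hindered amine (Williamson-type etherification) places the future C6 on the C2 oxygen as a formaldehyde acetal under conditions too mild for retro-aldol cleavage or oxa-Michael addition of the hydroxy acrylate.

Step 5
Reactants: 7 methyl (3R)-3-(methoxymethoxy)-2-methylidene-8-(trimethylsilyl)oct-6-enoate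
Product: 9 methyl 2-[(2R,5R)-5-ethenyloxan-2-yl]prop-2-enoate, via oxocarbenium triflate 8 (not isolated)
Conditions: Me3SiOTf (0.3 equiv), 2,6-di-tert-butyl-4-methylpyridine (0.1 equiv), CH2Cl2, −78 → −20 °C
Reagents that add atoms: none
Why: Me3SiOTf silylates the less hindered methoxy oxygen of the formaldehyde acetal and expels methoxytrimethylsilane to leave the alkoxymethyl oxocarbenium ion 8, whose CH2 carbon is attacked by the γ-carbon of the allylsilane, after which the β-silyl cation gives up Me3Si+ to triflate, regenerating the promoter and leaving the vinyl group (intramolecular Hosomi–Sakurai reaction). The closest known reaction type is the Lewis-acid-promoted cyclisation of ω-silylallyl alkoxymethyl ethers to 3-vinyl oxolanes and oxanes. The oxane closes in a 6-exo-trig mode with respect to the allylsilane C=C, the C=O+ unit lying inside the new ring. The new stereocentre C5 is controlled by C2 through a chair-like transition state in which the C2 substituent and the reacting alkenyl arm are both pseudo-equatorial, which should give the 2,5-trans oxane, and the E and Z allylsilanes should funnel into the same C5 configuration because the alkene geometry is erased when the vinyl group forms. The step needs ionisation on the methoxy side of the acetal and attack by the allylsilane only: the acrylate alkene is electron-poor and not nucleophilic, the 6-exo trapping is the only irreversible exit for the cation, and the hindered pyridine suppresses acid-induced protodesilylation.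

Step 6
Reactants: 9 methyl 2-[(2R,5R)-5-ethenyloxan-2-yl]prop-2-enoate
Product: 10 methyl 2-[(2R,5R)-5-(3-oxopropyl)oxan-2-yl]prop-2-enoate
Conditions: Rh(acac)(CO)2 (1 mol%), BiPhePhos (2 mol%), CO/H2 (1:1, 5 bar), toluene, 60 °C
Reagents that add atoms: carbon monoxide, [C-]#[O+] (H2 supplies hydrogen only)
Why: Rhodium-catalysed hydroformylation with a bulky chelating bisphosphite is strongly linear-selective for monosubstituted alkenes, so H and CHO should add across the vinyl group with the formyl carbon at the terminus, while the 1,1-disubstituted, ester-conjugated acrylate alkene reacts much more slowly and C5 carries no acidic hydrogen.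

Step 7
Reactants: 11 (5E)-6,10-dimethylundeca-5,9-dien-2-one ((E)-geranylacetone)
Product: 13 (5E)-6,10-dimethylundeca-1,5,9-trien-2-yl trifluoromethanesulfonate, via potassium enolate 12 (not isolated)
Conditions: KN(SiMe3)2, THF, −78 °C; then PhNTf2, −78 → 0 °C
Reagents that add atoms: N-phenylbis(trifluoromethanesulfonimide), O=S(=O)(N(c1ccccc1)S(=O)(=O)C(F)(F)F)C(F)(F)F; potassium bis(trimethylsilyl)amide, C[Si](C)(C)[N-][Si](C)(C)C.[K+] (its potassium is carried by intermediate 12 only)
Why: Kinetic deprotonation of the methyl ketone on the methyl side by a hindered amide base at −78 °C followed by O-sulfonylation of the enolate with N-phenyltriflimide (enol triflate formation) should give the 1-alken-2-yl triflate and leave the E-trisubstituted alkene untouched.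

Step 8
Reactants: 10 methyl 2-[(2R,5R)-5-(3-oxopropyl)oxan-2-yl]prop-2-enoate; 13 (5E)-6,10-dimethylundeca-1,5,9-trien-2-yl trifluoromethanesulfonate
Product: 15 methyl 2-[(2R,5S)-5-[(3R,7E)-3-hydroxy-8,12-dimethyl-4-methylidenetrideca-7,11-dien-1-yl]oxan-2-yl]prop-2-enoate, via trimethylsilyl ether 14 (not isolated)
Conditions: CrCl2 (10 mol%), N-[2-(4-isopropyl-4,5-dihydro-1,3-oxazol-2-yl)-6-methylphenyl]methanesulfonamide (12 mol%, the antipode that directs Si-face addition), Et3N (20 mol%), NiCl2(dmp) (2 mol%, dmp = 2,9-dimethyl-1,10-phenanthroline), Mn (2 equiv), LiCl (2 equiv), Me3SiCl (2 equiv), MeCN, rt; then aq. citric acid, THF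
Reagents that add atoms: chlorotrimethylsilane, C[Si](C)(C)Cl (its silyl group is carried by intermediate 14 only)
Why: Catalytic asymmetric Nozaki–Hiyama–Kishi coupling, in which zerovalent nickel inserts into the alkenyl triflate, transmetalation gives an alkenyl species of trivalent chromium that adds to aldehydes but not to esters or acrylates, Me3SiCl with Mn turns the chromium over, and the chromium-bound chiral sulfonamide directs the alkenyl group to the Si face of the aldehyde so that the 3R carbinol is set by catalyst control, the ring stereocentres being too remote to interfere.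

Step 9
Reactants: 15 methyl 2-[(2R,5S)-5-[(3R,7E)-3-hydroxy-8,12-dimethyl-4-methylidenetrideca-7,11-dien-1-yl]oxan-2-yl]prop-2-enoate
Product: 17 2-[(2R,5S)-5-[(3R,7E)-3-hydroxy-8,12-dimethyl-4-methylidenetrideca-7,11-dien-1-yl]oxan-2-yl]prop-2-enoic acid, via lithium carboxylate 16 (not isolated)
Conditions: LiOH·H2O, THF/H2O (3:1), 0 °C → rt; then 1 M HCl to pH 3
Reagents that add atoms: lithium hydroxide, [Li+].[OH-]
Why: Saponification of the methyl ester by hydroxide and acidification of the carboxylate should liberate the acrylic acid, while the allylic alcohol, the oxane and the three stereocentres, none of which bears an acidic hydrogen, stay untouched.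

**Compound list**

1 | pent-4-enal | C=CCCC=O | starting material
2 | allyltrimethylsilane | C=CC[Si](C)(C)C | starting material
3 | 6-(trimethylsilyl)hex-4-enal (4E/4Z mixture) | O=CCCC=CC[Si](C)(C)C | intermediate
4 | 1,1,1,3,3,3-hexafluoropropan-2-yl prop-2-enoate | C=CC(=O)OC(C(F)(F)F)C(F)(F)F | starting material
5 | 1,1,1,3,3,3-hexafluoropropan-2-yl (3R)-3-hydroxy-2-methylidene-8-(trimethylsilyl)oct-6-enoate (6E/6Z mixture) | C[Si](C)(C)CC=CCC[C@H](C(=C)C(=O)OC(C(F)(F)F)C(F)(F)F)O | intermediate
6 | methyl (3R)-3-hydroxy-2-methylidene-8-(trimethylsilyl)oct-6-enoate (6E/6Z mixture) | C[Si](C)(C)CC=CCC[C@H](C(=C)C(=O)OC)O | intermediate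
7 | methyl (3R)-3-(methoxymethoxy)-2-methylidene-8-(trimethylsilyl)oct-6-enoate (6E/6Z mixture) | C[Si](C)(C)CC=CCC[C@H](C(=C)C(=O)OC)OCOC | intermediate
8 | [(3R)-1-methoxy-2-methylidene-1-oxo-8-(trimethylsilyl)oct-6-en-3-yl](methylidene)oxonium trifluoromethanesulfonate (not isolated) | C[Si](C)(C)CC=CCC[C@H](C(=C)C(=O)OC)[O+]=C.[O-]S(=O)(=O)C(F)(F)F | intermediate
9 | methyl 2-[(2R,5R)-5-ethenyloxan-2-yl]prop-2-enoate | C=C[C@H]1CC[C@H](C(=C)C(=O)OC)OC1 | intermediate
10 | methyl 2-[(2R,5R)-5-(3-oxopropyl)oxan-2-yl]prop-2-enoate | O=CCC[C@H]1CC[C@H](C(=C)C(=O)OC)OC1 | intermediate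
11 | (5E)-6,10-dimethylundeca-5,9-dien-2-one ((E)-geranylacetone) | CC(=O)CC/C=C(\C)CCC=C(C)C | starting material
12 | potassium (5E)-6,10-dimethylundeca-1,5,9-trien-2-olate (not isolated) | [K+].[O-]C(=C)CC/C=C(\C)CCC=C(C)C | intermediate
13 | (5E)-6,10-dimethylundeca-1,5,9-trien-2-yl trifluoromethanesulfonate | C=C(OS(=O)(=O)C(F)(F)F)CC/C=C(\C)CCC=C(C)C | intermediate
14 | O-trimethylsilyl ether of 15 at the side-chain carbinol (not isolated) | C=C(CC/C=C(\C)CCC=C(C)C)[C@H](O[Si](C)(C)C)CC[C@H]1CC[C@H](C(=C)C(=O)OC)OC1 | intermediate
15 | methyl 2-[(2R,5S)-5-[(3R,7E)-3-hydroxy-8,12-dimethyl-4-methylidenetrideca-7,11-dien-1-yl]oxan-2-yl]prop-2-enoate | C=C(CC/C=C(\C)CCC=C(C)C)[C@H](O)CC[C@H]1CC[C@H](C(=C)C(=O)OC)OC1 | intermediate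
16 | lithium salt of 17 (not isolated) | C=C(CC/C=C(\C)CCC=C(C)C)[C@H](O)CC[C@H]1CC[C@H](C(=C)C(=O)[O-])OC1.[Li+] | intermediate
17 | 2-[(2R,5S)-5-[(3R,7E)-3-hydroxy-8,12-dimethyl-4-methylidenetrideca-7,11-dien-1-yl]oxan-2-yl]prop-2-enoic acid | C=C(CC/C=C(\C)CCC=C(C)C)[C@H](O)CC[C@H]1CC[C@H](C(=C)C(=O)O)OC1 | target

**Step count**

Total: 9 steps. Longest linear sequence: 8 steps (steps 1–6, 8 and 9 from pent-4-enal); step 7 is a one-step branch.

**Steps most likely to fail, with fallbacks**

Step 5 (ring closure). The acetal may ionise on the wrong oxygen, so that the whole methoxymethyl group is lost instead of methanol. Traces of acid may also protodesilylate the allylsilane before the ring closes, and the chair preference that sets C5 may be incomplete at the temperature needed for ionisation. The fallback sets out from 6 and comes back at 9. Alcohol 6 is converted with Me2S and benzoyl peroxide (MeCN, 0 °C, Pummerer-type methylthiomethylation) into the O,S-acetal methyl (3R)-2-methylidene-3-[(methylsulfanyl)methoxy]-8-(trimethylsilyl)oct-6-enoate F1. Soft S-methylation with MeOTf (2,6-di-tert-butyl-4-methylpyridine, CH2Cl2, −78 → −40 °C) then gives the dimethylsulfonium triflate F2. Loss of dimethyl sulfide from F2 can only produce the oxocarbenium triflate 8, under non-acidic conditions and at lower temperature, and 8 closes to 9 as in the main route.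

Step 6 (hydroformylation). The rhodium hydride may also hydroformylate, hydrogenate or isomerise at the acrylate, or formylate the vinyl group at its internal carbon. The fallback sets out from 9 and comes back at 10. Cross-metathesis of 9 with (E)-but-2-enal (second-generation Hoveyda–Grubbs catalyst, CH2Cl2, 40 °C) should give the enal methyl 2-[(2R,5R)-5-[(1E)-3-oxoprop-1-en-1-yl]oxan-2-yl]prop-2-enoate F3, the electron-poor 1,1-disubstituted acrylate staying out of the metathesis. Iminium-catalysed transfer hydrogenation with the Hantzsch ester (diethyl 2,6-dimethyl-1,4-dihydropyridine-3,5-dicarboxylate) and dibenzylammonium trifluoroacetate (THF, 0 °C) should then reduce only the enal C=C, which the amine activates while the acrylate is left alone, to give 10.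

Step 8 (asymmetric Ni/Cr coupling). Facial selection at the unbranched aldehyde by the chromium-bound ligand may be insufficient, so that both configurations of the new carbinol form. The fallback sets out from the epimer mixture that step 8 would then deliver, 15 together with its 3S epimer methyl 2-[(2R,5S)-5-[(3S,7E)-3-hydroxy-8,12-dimethyl-4-methylidenetrideca-7,11-dien-1-yl]oxan-2-yl]prop-2-enoate F4, and comes back at 15. Dess–Martin periodinane (NaHCO3, CH2Cl2, 0 °C) should oxidise both epimers to the enone methyl 2-[(2R,5R)-5-[(7E)-8,12-dimethyl-4-methylidene-3-oxotrideca-7,11-dien-1-yl]oxan-2-yl]prop-2-enoate F5. Corey–Bakshi–Shibata reduction of F5 ((S)-2-methyl-CBS-oxazaborolidine, catecholborane, toluene, −78 °C), with the alkenyl group acting as the large substituent, should give the catecholborate of the 3R alcohol F6, which is hydrolysed on work-up to 15. The stereocentre is then set by ketone reduction instead of by C–C bond formation.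

Further compounds
F1 | step 5 | methyl (3R)-2-methylidene-3-[(methylsulfanyl)methoxy]-8-(trimethylsilyl)oct-6-enoate | C[Si](C)(C)CC=CCC[C@H](C(=C)C(=O)OC)OCSC
F2 | step 5 | ({[(3R)-1-methoxy-2-methylidene-1-oxo-8-(trimethylsilyl)oct-6-en-3-yl]oxy}methyl)dimethylsulfonium trifluoromethanesulfonate (not isolated) | C[Si](C)(C)CC=CCC[C@H](C(=C)C(=O)OC)OC[S+](C)C.[O-]S(=O)(=O)C(F)(F)F
F3 | step 6 | methyl 2-[(2R,5R)-5-[(1E)-3-oxoprop-1-en-1-yl]oxan-2-yl]prop-2-enoate | O=C/C=C/[C@H]1CC[C@H](C(=C)C(=O)OC)OC1
F4 | step 8 | methyl 2-[(2R,5S)-5-[(3S,7E)-3-hydroxy-8,12-dimethyl-4-methylidenetrideca-7,11-dien-1-yl]oxan-2-yl]prop-2-enoate | C=C(CC/C=C(\C)CCC=C(C)C)[C@@H](O)CC[C@H]1CC[C@H](C(=C)C(=O)OC)OC1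
F5 | step 8 | methyl 2-[(2R,5R)-5-[(7E)-8,12-dimethyl-4-methylidene-3-oxotrideca-7,11-dien-1-yl]oxan-2-yl]prop-2-enoate | C=C(CC/C=C(\C)CCC=C(C)C)C(=O)CC[C@H]1CC[C@H](C(=C)C(=O)OC)OC1
F6 | step 8 | 1,3,2-benzodioxaborol-2-yl ether of 15 at the side-chain carbinol (not isolated) | C=C(CC/C=C(\C)CCC=C(C)C)[C@H](OB1Oc2ccccc2O1)CC[C@H]1CC[C@H](C(=C)C(=O)OC)OC1
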